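The γ-lactone carbon Cq (bearing the ring oxygen and a carboxyl) and its neighbour Cα (bearing a carboxyl and the decyl chain) are vicinal, and the Cα carboxyl carbon, Cα, Cq, lactone CH2 carbons C3 and C4 and lactone carbonyl C5 form a six-carbon loop that can be drawn as a cyclohex-3-ene. One catalytic enantioselective endo Diels–Alder reaction between an (E)-1-alkylbutadiene carrying the silylated ω-hydroxydecyl chain and 2-(benzoyloxy)acrolein therefore forms Cα–Cq and C3–C4 and sets both stereocentres. Later cleavage of the ring alkene gives the Cα carboxyl and C5, which lactonises onto the Cq oxygen. (R)-Malic acid is attached last.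

Key step: step 8

Assumption 1: the (S)-configured oxazaborolidinium is taken to deliver the diene to the Re face of the benzoyloxy-bearing alkene carbon, as the formyl C–H···O binding model for 2-substituted acroleins predicts; the (R)-catalyst would be used in the same way if the sense had to be reversed.

Assumption 2: in step 11 lactone closure is taken to precede loss of the silyl group; the opposite order leads to the same product 17.

Step 1
Reactants: 1 undec-10-en-1-ol
Product: 2 tert-butyl(dimethyl)(undec-10-en-1-yloxy)silane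
Conditions: TBSCl, imidazole, DMF, 0 °C → rt
Reagents that add atoms: tert-butyldimethylsilyl chloride, CC(C)(C)[Si](C)(C)Cl
Why: Imidazole-promoted silylation of a primary alcohol (TBS protection) is reliable and leaves the terminal alkene untouched.

Step 2
Reactants: 2 tert-butyl(dimethyl)(undec-10-en-1-yloxy)silane
Product: 3 11-{[tert-butyl(dimethyl)silyl]oxy}undecan-1-ol
Conditions: 9-BBN, THF, 0 °C → rt; then NaOH (aq), H2O2, 0 °C → rt
Reagents that add atoms: hydrogen peroxide, OO
Why: Brown hydroboration–oxidation with the bulky 9-BBN places boron, and then oxygen, on the terminal carbon, and the silyl ether is inert to both stages.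

Step 3
Reactants: 3 11-{[tert-butyl(dimethyl)silyl]oxy}undecan-1-ol
Product: 4 11-{[tert-butyl(dimethyl)silyl]oxy}undecanal
Conditions: TEMPO (cat.), PhI(OAc)2, CH2Cl2, rt
Reagents that add atoms: none
Why: TEMPO-catalysed alcohol oxidation with PhI(OAc)2 as terminal oxidant stops at the aldehyde under near-neutral conditions that spare the silyl ether.

Step 4
Reactants: 4 11-{[tert-butyl(dimethyl)silyl]oxy}undecanal
Product: 5 (2E)-13-{[tert-butyl(dimethyl)silyl]oxy}tridec-2-enal
Conditions: Ph3P=CHCHO (1.05 equiv), toluene, 80 °C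
Reagents that add atoms: (triphenylphosphoranylidene)acetaldehyde, O=CC=P(c1ccccc1)(c1ccccc1)c1ccccc1
Why: Wittig olefination with the stabilised formylmethylene ylide should give the (E)-enal, and the near-stoichiometric ylide charge limits a second homologation of the product.

Step 5
Reactants: 5 (2E)-13-{[tert-butyl(dimethyl)silyl]oxy}tridec-2-enal
Product: 6 tert-butyl(dimethyl)[(11E)-tetradeca-11,13-dien-1-yloxy]silane
Conditions: Ph3PCH3Br, KOtBu, THF, 0 °C → rt
Reagents that add atoms: methyltriphenylphosphonium bromide, C[P+](c1ccccc1)(c1ccccc1)c1ccccc1.[Br-]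
Why: Wittig methylenation of the enal carbonyl creates the terminal vinyl group without touching the existing (E)-alkene, so the (E)-1-alkylbutadiene results.

Step 6
Reactants: 7 2,2-dimethyl-1,3-dioxan-5-one; 8 benzoyl chloride
Product: 9 2,2-dimethyl-4H-1,3-dioxin-5-yl benzoate
Conditions: Et3N, DMAP (cat.), CH2Cl2, 0 °C → rt
Reagents that add atoms: none
Why: Soft enolisation of the α,α'-dialkoxy ketone by Et3N and O-acylation through the DMAP–benzoyl adduct give the enol benzoate (enol ester formation).

Step 7
Reactants: 9 2,2-dimethyl-4H-1,3-dioxin-5-yl benzoate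
Product: 10 2-(benzoyloxy)acrolein (3-oxoprop-1-en-2-yl benzoate)
Conditions: toluene, 110 °C; concentrate and use at once
Reagents that add atoms: none
Why: Thermal retro-hetero-Diels–Alder fragmentation of the 4H-1,3-dioxin expels acetone and unveils the 2-acyloxyacrolein, driven by loss of the volatile ketone.

Step 8
Reactants: 6 tert-butyl(dimethyl)[(11E)-tetradeca-11,13-dien-1-yloxy]silane; 10 2-(benzoyloxy)acrolein (1.5 equiv)
Product: 11 (1R,2R)-2-(10-{[tert-butyl(dimethyl)silyl]oxy}decyl)-1-formylcyclohex-3-en-1-yl benzoate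
Conditions: (S)-3,3-diphenyl-1-(o-tolyl)tetrahydro-1H,3H-pyrrolo[1,2-c][1,3,2]oxazaborole (20 mol%), Tf2NH (18 mol%), CH2Cl2, −78 → −40 °C
Reagents that add atoms: none
Why: The N-protonated oxazaborolidine binds the formyl oxygen of 10 at boron and lowers its LUMO, and a concerted, asynchronous [4+2] cycloaddition follows in which the free diene terminus C14 bonds to the dienophile CH2 and the chain-bearing C11 to the benzoyloxy carbon (the 1,2 orientation set by the largest frontier coefficients). The closest known reaction type is the oxazaborolidinium-catalysed enantioselective Diels–Alder reaction of 2-substituted acroleins such as methacrolein and 2-bromoacrolein with acyclic dienes, and 2-acyloxyacroleins are established dienophiles. The single new ring, the cyclohexene, closes by suprafacial–suprafacial addition across the s-cis diene. The relative configuration of C1 and C2 follows from the (E)-geometry of the diene together with endo placement of the boron-bound formyl group (chain cis to CHO, trans to the benzoate), and the absolute configuration from the catalyst, whose phenyl group cis to the bound aldehyde shields one face of the s-trans enal so that the diene should add to the Re face of the benzoyloxy carbon, giving 1R and therefore 2R. The step needs 1,2 regioselectivity (secured by the donor alkyl terminus and the captodative acceptor carbon), endo selectivity (secured by formyl activation in an acyclic diene–acyclic dienophile pair, which lacks the bridge repulsion that turns 2-substituted acroleins exo with cyclopentadiene) and one enantioface (secured by the catalyst; Tf2NH is kept below the oxazaborolidine charge so that no free acid attacks the silyl ether or the diene).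

Step 9
Reactants: 11 (1R,2R)-2-(10-{[tert-butyl(dimethyl)silyl]oxy}decyl)-1-formylcyclohex-3-en-1-yl benzoate
Product: 12 (1R,2R)-1-(benzoyloxy)-2-(10-{[tert-butyl(dimethyl)silyl]oxy}decyl)cyclohex-3-ene-1-carboxylic acid
Conditions: NaClO2, NaH2PO4, 2-methyl-2-butene, t-BuOH/THF/H2O, rt
Reagents that add atoms: sodium chlorite, [Na+].[O-]Cl=O
Why: Pinnick oxidation converts the non-enolisable aldehyde into the acid under buffered conditions, with 2-methyl-2-butene scavenging HOCl so that the ring alkene and both stereocentres stay untouched.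

Step 10
Reactants: 12 (1R,2R)-1-(benzoyloxy)-2-(10-{[tert-butyl(dimethyl)silyl]oxy}decyl)cyclohex-3-ene-1-carboxylic acid
Product: 14 (3R,4S)-3-(benzoyloxy)-14-{[tert-butyl(dimethyl)silyl]oxy}tetradecane-1,3,4-tricarboxylic acid, via dialdehyde acid 13 (not isolated)
Conditions: O3, MeCN/H2O (9:1), 0 °C; N2 purge; then NaClO2, NaH2PO4, 2-methyl-2-butene, 0 °C → rt
Reagents that add atoms: ozone, [O-][O+]=O; water, O; sodium chlorite, [Na+].[O-]Cl=O
Why: Ozonolysis in aqueous acetonitrile, where water intercepts the carbonyl oxide and releases the aldehydes directly, followed by Pinnick oxidation in the same flask, cleaves the ring C=C to two carboxyl groups in a mildly acidic medium that should neither enolise the Cα aldehyde nor eliminate the benzoate.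

Step 11
Reactants: 14 (3R,4S)-3-(benzoyloxy)-14-{[tert-butyl(dimethyl)silyl]oxy}tetradecane-1,3,4-tricarboxylic acid
Product: 17 (2R)-2-[(1S)-1-carboxy-11-hydroxyundecyl]-5-oxooxolane-2-carboxylic acid, via hydroxy triacid 15 (not isolated), via silyl lactone diacid 16 (not isolated)
Conditions: LiOH, THF/H2O, 50 °C; then HCl (aq) to pH 1, 40 °C
Reagents that add atoms: none
Why: Saponification of the benzoate by acyl–oxygen cleavage frees the tertiary hydroxyl without touching the C–O bond at Cq, acidification drives γ-lactonisation onto the CH2CH2CO2H arm (the only alternative being a strained β-lactone), and the aqueous HCl also removes the primary silyl ether.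

Step 12
Reactants: 18 (R)-malic acid
Product: 19 (3R)-2,5-dioxooxolan-3-yl trifluoroacetate
Conditions: (CF3CO)2O (neat), 0 °C → rt; evaporate
Reagents that add atoms: trifluoroacetic anhydride, O=C(OC(=O)C(F)(F)F)C(F)(F)F
Why: Trifluoroacetic anhydride acylates the hydroxyl and dehydrates the 1,4-diacid to the cyclic anhydride without breaking a bond at the stereocentre (mixed-anhydride cyclodehydration).

Step 13
Reactants: 17 (2R)-2-[(1S)-1-carboxy-11-hydroxyundecyl]-5-oxooxolane-2-carboxylic acid; 19 (3R)-2,5-dioxooxolan-3-yl trifluoroacetate (3 equiv)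
Product: 21 (2R)-2-[(1S)-1-carboxy-11-{[(2R)-3-carboxy-2-hydroxypropanoyl]oxy}undecyl]-5-oxooxolane-2-carboxylic acid, via trifluoroacetyl malate ester 20 (not isolated)
Conditions: THF, rt → 40 °C; then H2O, rt
Reagents that add atoms: none
Why: Alcoholysis of the cyclic anhydride should occur at the carbonyl next to the electron-poor trifluoroacetoxy carbon, giving the 1-ester of malic acid regioselectively, and the labile trifluoroacetate is hydrolysed during the aqueous stage (anhydride ring-opening esterification).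

Compound list
1 | undec-10-en-1-ol | C=CCCCCCCCCCO | starting material
2 | tert-butyl(dimethyl)(undec-10-en-1-yloxy)silane | C=CCCCCCCCCCO[Si](C)(C)C(C)(C)C | intermediate
3 | 11-{[tert-butyl(dimethyl)silyl]oxy}undecan-1-ol | OCCCCCCCCCCCO[Si](C)(C)C(C)(C)C | intermediate
4 | 11-{[tert-butyl(dimethyl)silyl]oxy}undecanal | O=CCCCCCCCCCCO[Si](C)(C)C(C)(C)C | intermediate
5 | (2E)-13-{[tert-butyl(dimethyl)silyl]oxy}tridec-2-enal | O=C/C=C/CCCCCCCCCCO[Si](C)(C)C(C)(C)C | intermediate
6 | tert-butyl(dimethyl)[(11E)-tetradeca-11,13-dien-1-yloxy]silane | C=C/C=C/CCCCCCCCCCO[Si](C)(C)C(C)(C)C | intermediate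
7 | 2,2-dimethyl-1,3-dioxan-5-one | CC1(C)OCC(=O)CO1 | starting material
8 | benzoyl chloride | O=C(Cl)c1ccccc1 | starting material
9 | 2,2-dimethyl-4H-1,3-dioxin-5-yl benzoate | CC1(C)OCC(OC(=O)c2ccccc2)=CO1 | intermediate
10 | 2-(benzoyloxy)acrolein (3-oxoprop-1-en-2-yl benzoate) | C=C(C=O)OC(=O)c1ccccc1 | intermediate
11 | (1R,2R)-2-(10-{[tert-butyl(dimethyl)silyl]oxy}decyl)-1-formylcyclohex-3-en-1-yl benzoate | CC(C)(C)[Si](C)(C)OCCCCCCCCCC[C@@H]1C=CCC[C@]1(OC(=O)c2ccccc2)C=O | intermediate
12 | (1R,2R)-1-(benzoyloxy)-2-(10-{[tert-butyl(dimethyl)silyl]oxy}decyl)cyclohex-3-ene-1-carboxylic acid | CC(C)(C)[Si](C)(C)OCCCCCCCCCC[C@@H]1C=CCC[C@]1(OC(=O)c2ccccc2)C(=O)O | intermediate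
13 | (2R,3S)-2-(benzoyloxy)-13-{[tert-butyl(dimethyl)silyl]oxy}-3-formyl-2-(3-oxopropyl)tridecanoic acid (dialdehyde acid) | CC(C)(C)[Si](C)(C)OCCCCCCCCCC[C@H](C=O)[C@@](CCC=O)(OC(=O)c1ccccc1)C(=O)O | intermediate
14 | (3R,4S)-3-(benzoyloxy)-14-{[tert-butyl(dimethyl)silyl]oxy}tetradecane-1,3,4-tricarboxylic acid | CC(C)(C)[Si](C)(C)OCCCCCCCCCC[C@H](C(=O)O)[C@@](CCC(=O)O)(OC(=O)c1ccccc1)C(=O)O | intermediate
15 | (3R,4S)-14-{[tert-butyl(dimethyl)silyl]oxy}-3-hydroxytetradecane-1,3,4-tricarboxylic acid (hydroxy triacid; present as its lithium salt until the acid is added) | CC(C)(C)[Si](C)(C)OCCCCCCCCCC[C@H](C(=O)O)[C@@](CCC(=O)O)(O)C(=O)O | intermediate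
16 | (2R)-2-[(1S)-11-{[tert-butyl(dimethyl)silyl]oxy}-1-carboxyundecyl]-5-oxooxolane-2-carboxylic acid (silyl lactone diacid) | CC(C)(C)[Si](C)(C)OCCCCCCCCCC[C@H](C(=O)O)[C@@]1(C(=O)O)CCC(=O)O1 | intermediate
17 | (2R)-2-[(1S)-1-carboxy-11-hydroxyundecyl]-5-oxooxolane-2-carboxylic acid | OCCCCCCCCCC[C@H](C(=O)O)[C@@]1(C(=O)O)CCC(=O)O1 | intermediate
18 | (R)-malic acid | O[C@H](CC(O)=O)C(O)=O | starting material
19 | (3R)-2,5-dioxooxolan-3-yl trifluoroacetate | O=C1C[C@@H](OC(=O)C(F)(F)F)C(=O)O1 | intermediate
20 | (2R)-2-[(1S)-1-carboxy-11-{[(2R)-3-carboxy-2-(trifluoroacetoxy)propanoyl]oxy}undecyl]-5-oxooxolane-2-carboxylic acid (trifluoroacetyl malate ester) | O=C(O)C[C@@H](OC(=O)C(F)(F)F)C(=O)OCCCCCCCCCC[C@H](C(=O)O)[C@@]1(C(=O)O)CCC(=O)O1 | intermediate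
21 | (2R)-2-[(1S)-1-carboxy-11-{[(2R)-3-carboxy-2-hydroxypropanoyl]oxy}undecyl]-5-oxooxolane-2-carboxylic acid | O=C(O)C[C@@H](O)C(=O)OCCCCCCCCCC[C@H](C(=O)O)[C@@]1(C(=O)O)CCC(=O)O1 | target

Total step count: 13. Longest linear sequence: 10 steps (steps 1–5, 8–11 and 13).

Steps most likely to fail

Step 8. Turnover of the cationic boron catalyst may be slow with a weakly activated 1-alkyldiene while the benzoate carbonyl competes for boron, and enantioface or endo discrimination may erode if the temperature has to be raised to compensate. The fallback gives up catalyst control in favour of resolution. It sets out from diene 6 and dienophile 10, which are combined under an achiral Lewis acid (SnCl4, CH2Cl2, −78 °C) to give the racemic endo adduct rac-(1R,2R)-2-(10-{[tert-butyl(dimethyl)silyl]oxy}decyl)-1-formylcyclohex-3-en-1-yl benzoate F1. Its enantiomers are separated by preparative chromatography on a chiral stationary phase; the (1S,2S)-2-(10-{[tert-butyl(dimethyl)silyl]oxy}decyl)-1-formylcyclohex-3-en-1-yl benzoate F2 is set aside, and the (1R,2R)-enantiomer is compound 11, where the route is rejoined.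

Step 11. Hydroxide attack on the hindered tertiary benzoate may stall because it has to approach a tricarboxylate, leaving the ester in place. The fallback removes the benzoate earlier, while only one carboxylate is present. It sets out from acid 12, which is saponified (LiOH, THF/H2O, 50 °C) to (1R,2R)-2-(10-{[tert-butyl(dimethyl)silyl]oxy}decyl)-1-hydroxycyclohex-3-ene-1-carboxylic acid F3. The ozonolysis–chlorite sequence of step 10 is then applied to F3; it passes through (2R,3S)-13-{[tert-butyl(dimethyl)silyl]oxy}-3-formyl-2-hydroxy-2-(3-oxopropyl)tridecanoic acid F4 and delivers hydroxy triacid 15, where the route is rejoined and the aqueous HCl stage of step 11 gives 17.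

Step 13. The free carboxyl groups of 17 may engage the cyclic anhydride (mixed anhydrides, oligomeric esters), and the poor solubility of the diacid in an aprotic solvent may hold back acylation of the ω-hydroxyl. The fallback masks the two acids and ends with a hydrogenolysis. It sets out from 17, which is alkylated at both carboxylates (BnBr, KHCO3, DMF, rt) to benzyl (2R)-2-[(1S)-1-(benzyloxycarbonyl)-11-hydroxyundecyl]-5-oxooxolane-2-carboxylate F5. Acylation of F5 with anhydride 19 in THF gives benzyl (2R)-2-[(1S)-1-(benzyloxycarbonyl)-11-{[(2R)-3-carboxy-2-(trifluoroacetoxy)propanoyl]oxy}undecyl]-5-oxooxolane-2-carboxylate F6, which on addition of water becomes benzyl (2R)-2-[(1S)-1-(benzyloxycarbonyl)-11-{[(2R)-3-carboxy-2-hydroxypropanoyl]oxy}undecyl]-5-oxooxolane-2-carboxylate F7. Hydrogenolysis of both benzyl esters (H2, Pd/C, EtOAc, rt) then gives the target 21.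

Further compounds
F1 | step 8 | rac-(1R,2R)-2-(10-{[tert-butyl(dimethyl)silyl]oxy}decyl)-1-formylcyclohex-3-en-1-yl benzoate (racemate, both enantiomers written) | CC(C)(C)[Si](C)(C)OCCCCCCCCCC[C@@H]1C=CCC[C@]1(OC(=O)c2ccccc2)C=O.CC(C)(C)[Si](C)(C)OCCCCCCCCCC[C@H]1C=CCC[C@@]1(OC(=O)c2ccccc2)C=O
F2 | step 8 | (1S,2S)-2-(10-{[tert-butyl(dimethyl)silyl]oxy}decyl)-1-formylcyclohex-3-en-1-yl benzoate | CC(C)(C)[Si](C)(C)OCCCCCCCCCC[C@H]1C=CCC[C@@]1(OC(=O)c2ccccc2)C=O
F3 | step 11 | (1R,2R)-2-(10-{[tert-butyl(dimethyl)silyl]oxy}decyl)-1-hydroxycyclohex-3-ene-1-carboxylic acid | CC(C)(C)[Si](C)(C)OCCCCCCCCCC[C@@H]1C=CCC[C@]1(O)C(=O)O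
F4 | step 11 | (2R,3S)-13-{[tert-butyl(dimethyl)silyl]oxy}-3-formyl-2-hydroxy-2-(3-oxopropyl)tridecanoic acid | CC(C)(C)[Si](C)(C)OCCCCCCCCCC[C@H](C=O)[C@@](CCC=O)(O)C(=O)O
F5 | step 13 | benzyl (2R)-2-[(1S)-1-(benzyloxycarbonyl)-11-hydroxyundecyl]-5-oxooxolane-2-carboxylate | OCCCCCCCCCC[C@H](C(=O)OCc1ccccc1)[C@@]1(C(=O)OCc2ccccc2)CCC(=O)O1
F6 | step 13 | benzyl (2R)-2-[(1S)-1-(benzyloxycarbonyl)-11-{[(2R)-3-carboxy-2-(trifluoroacetoxy)propanoyl]oxy}undecyl]-5-oxooxolane-2-carboxylate | O=C(O)C[C@@H](OC(=O)C(F)(F)F)C(=O)OCCCCCCCCCC[C@H](C(=O)OCc1ccccc1)[C@@]1(C(=O)OCc2ccccc2)CCC(=O)O1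
F7 | step 13 | benzyl (2R)-2-[(1S)-1-(benzyloxycarbonyl)-11-{[(2R)-3-carboxy-2-hydroxypropanoyl]oxy}undecyl]-5-oxooxolane-2-carboxylate | O=C(O)C[C@@H](O)C(=O)OCCCCCCCCCC[C@H](C(=O)OCc1ccccc1)[C@@]1(C(=O)OCc2ccccc2)CCC(=O)O1
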